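The plan opens the 12-membered lactone ring inside its heptamethylene tether, between the second and third CH2 counted from arene carbon C5 (furochromene numbering). The seven ring carbons between C5 and the carbinol carbon bear no substituent, so an alkene placed there disappears on hydrogenation. One ring-closing metathesis therefore forms the macrocycle from a diene whose cis-fused furo[2,3-b]chromene ketal, with all three of its stereocentres, is already finished: the 5-allyl-6-carboxylic acid esterified with (R)-oct-7-en-2-ol. The allyl group is carried from step 1 on a 3,5-dimethoxyphenyl core. This avoids any late C–H functionalisation beside the electron-rich C8–H.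

Key step: step 13

Assumption: enantiopure (S)-4-methyldihydrofuran-2(3H)-one and (S)-propylene oxide are bought as such. The tricyclic ketal is numbered O1, C2, C3, C3a, C4, C4a, C5–C8, C8a, O9, C9a.

Step 1
Reactants: 1 1-bromo-3,5-dimethoxybenzene; 2 allyl bromide
Product: 4 1-allyl-3,5-dimethoxybenzene, via 3,5-dimethoxyphenylmagnesium bromide 3 (not isolated)
Conditions: Mg, THF, reflux; then 2, 0 °C → rt
Reagents that add atoms: none
Why: Aryl Grignard formation followed by allylic substitution on allyl bromide is a classical C(sp2)–C(sp3) coupling to which the two methyl ethers are inert.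

Step 2
Reactants: 4 1-allyl-3,5-dimethoxybenzene
Product: 5 1-allyl-2-bromo-3,5-dimethoxybenzene
Conditions: NBS (1.0 equiv), MeCN, −10 → 0 °C, dark
Reagents that add atoms: N-bromosuccinimide, O=C1CCC(=O)N1Br
Why: Electrophilic aromatic bromination with NBS in acetonitrile should take one of the two equivalent positions para to a methoxy group and ortho to the allyl chain, because the doubly activated ring reacts far faster than a monosubstituted alkene and the site between the two ethers is the least accessible.

Step 3
Reactants: 5 1-allyl-2-bromo-3,5-dimethoxybenzene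
Product: 7 2-allyl-3-bromo-4,6-dimethoxybenzaldehyde, via aryl iminium chloride 6 (not isolated)
Conditions: POCl3, DMF, 0 → 70 °C; then aq NaOAc, rt
Reagents that add atoms: N,N-dimethylformamide, CN(C)C=O; water, O
Why: Vilsmeier–Haack formylation should take the only remaining position para to a methoxy group (ortho to the allyl chain) rather than the one flanked by both ethers, and the chloroiminium ion is too weak an electrophile for the terminal alkene.

Step 4
Reactants: 7 2-allyl-3-bromo-4,6-dimethoxybenzaldehyde
Product: 8 2-allyl-3-bromo-6-hydroxy-4-methoxybenzaldehyde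
Conditions: BCl3 (1.2 equiv), CH2Cl2, −78 → 0 °C; then H2O
Reagents that add atoms: none
Why: In this chelation-directed Lewis-acid ether cleavage BCl3 bridges the aldehyde oxygen and the ortho methoxy group, so only that ether loses its methyl group, while the para methoxy group, the alkene and the aryl bromide stay.

Step 5
Reactants: 8 2-allyl-3-bromo-6-hydroxy-4-methoxybenzaldehyde
Product: 9 2-allyl-3-bromo-4-methoxy-6-(methoxymethoxy)benzaldehyde
Conditions: MOMCl, i-Pr2NEt, CH2Cl2, 0 °C → rt
Reagents that add atoms: chloromethyl methyl ether, COCCl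
Why: Williamson-type O-alkylation of the phenol installs an acetal protecting group that withstands hydride, enolate and methyllithium and is removed by the acid of step 9.

Step 6
Reactants: 9 2-allyl-3-bromo-4-methoxy-6-(methoxymethoxy)benzaldehyde
Product: 10 [2-allyl-3-bromo-4-methoxy-6-(methoxymethoxy)phenyl]methanol
Conditions: NaBH4, MeOH, 0 °C
Reagents that add atoms: none
Why: Borohydride reduction of the aldehyde touches neither the alkene, the aryl bromide nor the acetal.

Step 7
Reactants: 10 [2-allyl-3-bromo-4-methoxy-6-(methoxymethoxy)phenyl]methanol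
Product: 11 3-allyl-2-bromo-4-(bromomethyl)-1-methoxy-5-(methoxymethoxy)benzene
Conditions: CBr4, PPh3, CH2Cl2, 0 °C; short silica plug, used at once
Reagents that add atoms: tetrabromomethane, BrC(Br)(Br)Br
Why: The Appel bromination converts the benzylic alcohol under neutral conditions that spare the MOM acetal and the alkene.

Step 8
Reactants: 11 3-allyl-2-bromo-4-(bromomethyl)-1-methoxy-5-(methoxymethoxy)benzene; 12 (S)-4-methyldihydrofuran-2(3H)-one
Product: 14 (3S,4S)-3-[2-allyl-3-bromo-4-methoxy-6-(methoxymethoxy)benzyl]-4-methyldihydrofuran-2(3H)-one, via lithium lactone enolate 13 (not isolated)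
Conditions: LiN(i-Pr)2 (LDA, 1.1 equiv), 12 (1.15 equiv), THF, −78 °C; then 11, DMPU, −78 → −40 °C
Reagents that add atoms: none
Why: SN2 alkylation of the gamma-lactone lithium enolate by the benzylic bromide should occur on the enolate face opposite the C4 methyl group, which sets C3 as (S), trans to the resident (S) centre.

Step 9
Reactants: 14 (3S,4S)-3-[2-allyl-3-bromo-4-methoxy-6-(methoxymethoxy)benzyl]-4-methyldihydrofuran-2(3H)-one
Product: 17 (3S,3aS,9aS)-5-allyl-6-bromo-7-methoxy-3,9a-dimethyl-2,3,3a,9a-tetrahydro-4H-furo[2,3-b]chromene, via MOM-protected lactol 15 (not isolated), via free phenol lactol 16 (not isolated)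
Conditions: MeLi (1.1 equiv), THF, −78 °C; then HCl in MeOH (1.25 M), −78 → 40 °C; concentrate
Reagents that add atoms: methyllithium, [Li]C
Why: 1,2-Addition of MeLi should stop at the lithium hemiketal at −78 °C, and the acid then removes the MOM group and closes the ketal under thermodynamic control, where the short CH2–aryl–O tether reaches C9a only on the face cis to its anchor at C3a (9aS, cis fusion) and the C3 methyl group sits on the convex face.

Step 10
Reactants: 17 (3S,3aS,9aS)-5-allyl-6-bromo-7-methoxy-3,9a-dimethyl-2,3,3a,9a-tetrahydro-4H-furo[2,3-b]chromene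
Product: 19 (3S,3aS,9aS)-5-allyl-7-methoxy-3,9a-dimethyl-2,3,3a,9a-tetrahydro-4H-furo[2,3-b]chromene-6-carboxylic acid, via aryllithium 18 (not isolated)
Conditions: n-BuLi (1.1 equiv), THF, −78 °C, 15 min; CO2 (g), −78 °C → rt; cold 1 M HCl to pH 4
Reagents that add atoms: carbon dioxide, O=C=O
Why: Bromine–lithium exchange is much faster at −78 °C than deprotonation of the allylic CH2 or of C8–H, and carboxylation of the aryllithium leaves the ketal and its three stereocentres untouched.

Step 11
Reactants: 20 5-bromopent-1-ene; 21 (S)-propylene oxide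
Product: 23 (S)-oct-7-en-2-ol, via pent-4-enylmagnesium bromide 22 (not isolated)
Conditions: Mg, THF; then CuBr·SMe2 (10 mol %), 21, −30 → 0 °C; 1 M HCl quench
Reagents that add atoms: none
Why: Copper-catalysed Grignard opening of the epoxide at its unsubstituted carbon does not touch the C–O stereocentre, so the (S) configuration is carried into the alcohol.

Step 12
Reactants: 19 (3S,3aS,9aS)-5-allyl-7-methoxy-3,9a-dimethyl-2,3,3a,9a-tetrahydro-4H-furo[2,3-b]chromene-6-carboxylic acid; 23 (S)-oct-7-en-2-ol
Product: 24 (R)-oct-7-en-2-yl (3S,3aS,9aS)-5-allyl-7-methoxy-3,9a-dimethyl-2,3,3a,9a-tetrahydro-4H-furo[2,3-b]chromene-6-carboxylate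
Conditions: PPh3, DIAD, toluene, 0 °C → rt
Reagents that add atoms: none
Why: Mitsunobu esterification makes the hindered carboxylate the nucleophile, so shielding of its carbonyl group is irrelevant, and SN2 displacement of the oxyphosphonium group inverts the carbinol from (S) to (R).

Step 13
Reactants: 24 (R)-oct-7-en-2-yl (3S,3aS,9aS)-5-allyl-7-methoxy-3,9a-dimethyl-2,3,3a,9a-tetrahydro-4H-furo[2,3-b]chromene-6-carboxylate
Product: 25 dehydro-lasiodiplactone A (ring alkene between the second and third tether carbon from C5, E/Z mixture)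
Conditions: RuCl2(=CHPh)(PCy3)(SIMes) (second-generation Grubbs catalyst, 5 mol %, two portions), 1,4-benzoquinone (10 mol %), CH2Cl2 (1 mM), reflux, argon sparge
Reagents that add atoms: none
Why: This is a ring-closing olefin metathesis by the Chauvin mechanism, in which the ruthenium benzylidene first exchanges with the open terminal alkene of the octenyl chain, the new alkylidene adds to the allyl C=C to give a ruthenacyclobutane, and cycloreversion releases the ring alkene while the Ru=CH2 carrier sheds ethene on the next turnover. The closest known reaction type is the metathesis closure of 12-membered resorcylic lactones from 2-allylbenzoates of oct-7-en-2-ol. The one ring formed is the 12-membered lactone, closed as a macrocyclisation that joins the two internal alkene carbons, each terminal =CH2 being expelled in ethene, which creates a single new C=C. No stereocentre is created, the four existing ones lie away from the reacting carbons, and the alkene geometry does not matter because step 14 removes it. The step needs cyclisation to beat oligomerisation and allyl-to-propenyl migration: the arene and the ester, twisted out of the arene plane by its two ortho neighbours, fix four ring atoms and keep both chain ends close, the 1 mM dilution with portionwise catalyst disfavours dimers, and benzoquinone intercepts ruthenium hydrides. The ketal, the aryl ethers and the hindered ester neither bind nor react with the catalyst.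

Step 14
Reactants: 25 dehydro-lasiodiplactone A
Product: 26 lasiodiplactone A
Conditions: H2 (1 atm), 10% Pd/C, EtOAc, rt
Reagents that add atoms: none
Why: Heterogeneous catalytic hydrogenation saturates both alkene isomers under neutral conditions, and the ketal, ester and aryl ethers are neither reducible nor hydrogenolysable.

Compound list
1 | 1-bromo-3,5-dimethoxybenzene | COc1cc(Br)cc(OC)c1 | starting material
2 | allyl bromide (3-bromoprop-1-ene) | C=CCBr | starting material
3 | 3,5-dimethoxyphenylmagnesium bromide | COc1cc(OC)cc([Mg]Br)c1 | intermediate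
4 | 1-allyl-3,5-dimethoxybenzene | C=CCc1cc(OC)cc(OC)c1 | intermediate
5 | 1-allyl-2-bromo-3,5-dimethoxybenzene | C=CCc1cc(OC)cc(OC)c1Br | intermediate
6 | N-(2-allyl-3-bromo-4,6-dimethoxybenzylidene)-N-methylmethanaminium chloride | C[N+](C)=Cc1c(CC=C)c(Br)c(OC)cc1OC.[Cl-] | intermediate
7 | 2-allyl-3-bromo-4,6-dimethoxybenzaldehyde | O=Cc1c(CC=C)c(Br)c(OC)cc1OC | intermediate
8 | 2-allyl-3-bromo-6-hydroxy-4-methoxybenzaldehyde | O=Cc1c(CC=C)c(Br)c(OC)cc1O | intermediate
9 | 2-allyl-3-bromo-4-methoxy-6-(methoxymethoxy)benzaldehyde | O=Cc1c(CC=C)c(Br)c(OC)cc1OCOC | intermediate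
10 | [2-allyl-3-bromo-4-methoxy-6-(methoxymethoxy)phenyl]methanol | OCc1c(CC=C)c(Br)c(OC)cc1OCOC | intermediate
11 | 3-allyl-2-bromo-4-(bromomethyl)-1-methoxy-5-(methoxymethoxy)benzene | BrCc1c(CC=C)c(Br)c(OC)cc1OCOC | intermediate
12 | (S)-4-methyldihydrofuran-2(3H)-one | O=C1C[C@H](C)CO1 | starting material
13 | lithium (S)-4-methyl-4,5-dihydrofuran-2-olate (enolate of 12) | [Li+].[O-]C1=C[C@H](C)CO1 | intermediate
14 | (3S,4S)-3-[2-allyl-3-bromo-4-methoxy-6-(methoxymethoxy)benzyl]-4-methyldihydrofuran-2(3H)-one | COCOc1cc(OC)c(Br)c(CC=C)c1C[C@H]1[C@H](C)COC1=O | intermediate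
15 | (3S,4S)-3-[2-allyl-3-bromo-4-methoxy-6-(methoxymethoxy)benzyl]-2,4-dimethyltetrahydrofuran-2-ol (anomer mixture, lithium alkoxide before the quench) | COCOc1cc(OC)c(Br)c(CC=C)c1C[C@H]1[C@H](C)COC1(C)O | intermediate
16 | (3S,4S)-3-(2-allyl-3-bromo-6-hydroxy-4-methoxybenzyl)-2,4-dimethyltetrahydrofuran-2-ol (anomer mixture) | Oc1cc(OC)c(Br)c(CC=C)c1C[C@H]1[C@H](C)COC1(C)O | intermediate
17 | (3S,3aS,9aS)-5-allyl-6-bromo-7-methoxy-3,9a-dimethyl-2,3,3a,9a-tetrahydro-4H-furo[2,3-b]chromene | COc1cc2c(c(CC=C)c1Br)C[C@H]1[C@H](C)CO[C@@]1(C)O2 | intermediate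
18 | 6-lithio derivative of 17 (aryllithium) | COc1cc2c(c(CC=C)c1[Li])C[C@H]1[C@H](C)CO[C@@]1(C)O2 | intermediate
19 | (3S,3aS,9aS)-5-allyl-7-methoxy-3,9a-dimethyl-2,3,3a,9a-tetrahydro-4H-furo[2,3-b]chromene-6-carboxylic acid | COc1cc2c(c(CC=C)c1C(=O)O)C[C@H]1[C@H](C)CO[C@@]1(C)O2 | intermediate
20 | 5-bromopent-1-ene | C=CCCCBr | starting material
21 | (S)-propylene oxide | C[C@H]1CO1 | starting material
22 | pent-4-enylmagnesium bromide | C=CCCC[Mg]Br | intermediate
23 | (S)-oct-7-en-2-ol | C[C@H](O)CCCCC=C | intermediate
24 | (R)-oct-7-en-2-yl (3S,3aS,9aS)-5-allyl-7-methoxy-3,9a-dimethyl-2,3,3a,9a-tetrahydro-4H-furo[2,3-b]chromene-6-carboxylate | COc1cc2c(c(CC=C)c1C(=O)O[C@H](C)CCCCC=C)C[C@H]1[C@H](C)CO[C@@]1(C)O2 | intermediate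
25 | dehydro-lasiodiplactone A (E/Z mixture at the ring alkene) | COc1cc2c(c3c1C(=O)O[C@H](C)CCCCC=CC3)C[C@H]1[C@H](C)CO[C@@]1(C)O2 | intermediate
26 | lasiodiplactone A | COc1cc2c(c3c1C(=O)O[C@H](C)CCCCCCC3)C[C@H]1[C@H](C)CO[C@@]1(C)O2 | target

Total step count: 14. Longest linear sequence: 13 steps (steps 1–10 and 12–14). Step 11 is the side branch.

Steps most likely to fail

Step 13. Intermolecular metathesis may outrun ring closure and give dimers and oligomers. The allyl double bond may also migrate into conjugation with the arene before closure, which would shorten the ring by one carbon. The fallback closes the ring at the ester C–O bond instead and sets out from acid 19 and alcohol 23. Cross-metathesis with an excess of 23 (second-generation Hoveyda–Grubbs catalyst RuCl2(=CH-C6H4-2-O-i-Pr)(SIMes), CH2Cl2, 40 °C) should give the unsaturated (S)-hydroxy seco acid F1. Hydrogenation (H2, Pd/C, EtOAc) should give the saturated (S)-hydroxy seco acid F2. A Mitsunobu macrolactonisation at high dilution (PPh3, DIAD, toluene) should then invert the carbinol to (R) and come back to the route at target 26.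

Step 8. The electron-rich benzylic bromide may ionise and self-condense before it meets the enolate. Substitution at the doubly ortho-flanked carbon may be slow, and proton exchange between product and enolate may lead to double alkylation and eroded trans selectivity. The fallback forms the same C–C bond by carbonyl addition, skips steps 6 and 7, and sets out from aldehyde 9 and lactone 12. Aldol addition of enolate 13 (THF, −78 °C) should give the beta-hydroxy lactone F3 as a diastereomer mixture. MsCl/Et3N should convert it into the benzylic mesylate F4, which DBU eliminates in the same flask to the benzylidene lactone F5. Conjugate reduction with LiBH(s-Bu)3 (THF, −78 °C), followed by equilibration of the alpha centre with DBU to the more stable trans isomer, comes back to the route at 14.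

Step 9. The hemiketal may collapse early and take up a second methyl group, or the lactone may be enolised instead of attacked. The formaldehyde equivalent released from the MOM group may also be captured at the electron-rich C8 position. The fallback replaces direct addition by an acyl-transfer sequence that cannot over-add and sets out from lactone 14. Aminolysis with MeNH(OMe)·HCl and AlMe3 (CH2Cl2, 0 °C) should give the hydroxy Weinreb amide F6. TBSCl/imidazole should give the silyl ether F7, and MeMgBr (THF, 0 °C) should stop at the methyl ketone F8 through the chelated tetrahedral intermediate. HCl in MeOH then removes both protecting groups and closes the ketal, coming back to the route at 17.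

Further compounds
F1 | step 13 | (3S,3aS,9aS)-5-[(7S)-7-hydroxyoct-2-en-1-yl]-7-methoxy-3,9a-dimethyl-2,3,3a,9a-tetrahydro-4H-furo[2,3-b]chromene-6-carboxylic acid (E/Z) | COc1cc2c(c(CC=CCCCC[C@H](C)O)c1C(=O)O)C[C@H]1[C@H](C)CO[C@@]1(C)O2
F2 | step 13 | (3S,3aS,9aS)-5-[(7S)-7-hydroxyoctyl]-7-methoxy-3,9a-dimethyl-2,3,3a,9a-tetrahydro-4H-furo[2,3-b]chromene-6-carboxylic acid | COc1cc2c(c(CCCCCCC[C@H](C)O)c1C(=O)O)C[C@H]1[C@H](C)CO[C@@]1(C)O2
F3 | step 8 | (4S)-3-{[2-allyl-3-bromo-4-methoxy-6-(methoxymethoxy)phenyl](hydroxy)methyl}-4-methyldihydrofuran-2(3H)-one (diastereomer mixture) | COCOc1cc(OC)c(Br)c(CC=C)c1C(O)C1[C@H](C)COC1=O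
F4 | step 8 | methanesulfonate of F3 | COCOc1cc(OC)c(Br)c(CC=C)c1C(OS(C)(=O)=O)C1[C@H](C)COC1=O
F5 | step 8 | (4S)-3-[2-allyl-3-bromo-4-methoxy-6-(methoxymethoxy)benzylidene]-4-methyldihydrofuran-2(3H)-one (either alkene geometry) | COCOc1cc(OC)c(Br)c(CC=C)c1C=C1[C@H](C)COC1=O
F6 | step 9 | (2S,3S)-2-[2-allyl-3-bromo-4-methoxy-6-(methoxymethoxy)benzyl]-4-hydroxy-N-methoxy-N,3-dimethylbutanamide | COCOc1cc(OC)c(Br)c(CC=C)c1C[C@H](C(=O)N(C)OC)[C@H](C)CO
F7 | step 9 | tert-butyldimethylsilyl ether of F6 | COCOc1cc(OC)c(Br)c(CC=C)c1C[C@H](C(=O)N(C)OC)[C@H](C)CO[Si](C)(C)C(C)(C)C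
F8 | step 9 | (3S,4S)-3-[2-allyl-3-bromo-4-methoxy-6-(methoxymethoxy)benzyl]-5-(tert-butyldimethylsilyloxy)-4-methylpentan-2-one | COCOc1cc(OC)c(Br)c(CC=C)c1C[C@H](C(C)=O)[C@H](C)CO[Si](C)(C)C(C)(C)C
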